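**Retrosynthetic overview**
- The C4 ketone comes from a C4 methyl ether by solvolysis to the alcohol and oxidation; both MOM ethers are removed last.
- The strategy rests on the unit C4–C4a–C8a–O1 of ring C, which is an ortho-quinone methide of ring A in masked form, and on C2 carrying the 4-hydroxyphenyl group. 4-Vinylphenol therefore supplies C2, C3 and ring B in one piece, forming C3–C4 and O1–C2.
- The quinone methide comes from the fully substituted salicylaldehyde 6 and trimethyl orthoformate; 6 comes from 2,4,6-trihydroxybenzaldehyde by twofold C-prenylation, 4-O-methylation and mono-MOM protection.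
- Ring order: ring A is bought, ring B arrives with the styrene, ring C is closed in the key step, which also sets C2, the only stereocentre kept.

Key step: step 5

Assumption: the sense of induction of the catalyst, (R)-TRIP = (R)-3,3'-bis(2,4,6-triisopropylphenyl)-1,1'-binaphthyl-2,2'-diyl hydrogen phosphate, cannot be predicted with confidence; the (R) acid is written and its mirror image would be used if it leads to the (2R) series. Compound 12 is drawn as the expected 2,4-cis isomer.

**Step 1**
Reactants: 1 2,4,6-trihydroxybenzaldehyde; 2 1-bromo-3-methylbut-2-ene (prenyl bromide)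
Product: 4 2,4,6-trihydroxy-3,5-bis(3-methylbut-2-en-1-yl)benzaldehyde, via mono-prenyl aldehyde 3 (not isolated)
Conditions: 2 (2.2 equiv), DBU (2.2 equiv), THF, 0 °C → rt; chromatography
Reagents that add atoms: none
Why: C-alkylation of a phloroglucinol phenoxide (Friedel–Crafts-type C-prenylation of an acylphloroglucinol), in which the two free ring carbons C3 and C5 are the carbon termini of the ambident anion, so two equivalents of bromide should give the 3,5-diprenyl aldehyde, separable from mono- and over-alkylated material.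

**Step 2**
Reactants: 4 2,4,6-trihydroxy-3,5-bis(3-methylbut-2-en-1-yl)benzaldehyde
Product: 5 2,6-dihydroxy-4-methoxy-3,5-bis(3-methylbut-2-en-1-yl)benzaldehyde
Conditions: MeI (1.05 equiv), K2CO3 (1.0 equiv), DMF, 0 °C → rt
Reagents that add atoms: iodomethane, CI
Why: Williamson ether synthesis, selective because the 4-hydroxyl is the only one not hydrogen-bonded to the formyl group and is the most acidic, so one equivalent of base and iodomethane should methylate it alone.

**Step 3**
Reactants: 5 2,6-dihydroxy-4-methoxy-3,5-bis(3-methylbut-2-en-1-yl)benzaldehyde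
Product: 6 2-hydroxy-4-methoxy-6-(methoxymethoxy)-3,5-bis(3-methylbut-2-en-1-yl)benzaldehyde
Conditions: MOMCl (1.1 equiv), i-Pr2NEt, CH2Cl2, 0 °C
Reagents that add atoms: chloromethyl methyl ether, COCCl
Why: MOM ether formation (Williamson-type alkylation) on one of two equivalent hydroxyls, after which the remaining hydroxyl is locked in a strong hydrogen bond to the aldehyde, so the reaction should stop at mono-protection.

**Step 4**
Reactants: 7 4-acetoxystyrene
Product: 8 4-vinylphenol
Conditions: K2CO3 (0.1 equiv), MeOH, 0 °C → rt; aq. NH4Cl; used at once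
Reagents that add atoms: none
Why: Base-catalysed transesterification of the aryl acetate frees the phenol under conditions too mild to polymerise the styrene, which is used immediately because it does not keep.

**Step 5**
Reactants: 6 2-hydroxy-4-methoxy-6-(methoxymethoxy)-3,5-bis(3-methylbut-2-en-1-yl)benzaldehyde; 8 4-vinylphenol; 9 trimethyl orthoformate
Product: 12 (2S,4S)-2-(4-hydroxyphenyl)-4,7-dimethoxy-5-(methoxymethoxy)-6,8-bis(3-methylbut-2-en-1-yl)chromane, via dimethyl acetal 10 (not isolated), via methoxy ortho-quinone methide 11 (not isolated)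
Conditions: (R)-TRIP (10 mol %), 9 (1.5 equiv), 5 Å MS, PhMe, rt; then 8 (1.5 equiv, slow addition), −30 °C; Et3N quench; chromatographic separation of the C4 epimers
Reagents that add atoms: none
Why: Proposed new method: the phosphoric acid first promotes acetal formation from 6 and the orthoformate, then ionises acetal 10 by loss of methanol to the methoxy ortho-quinone methide 11, held to the phosphate as a hydrogen-bonded oxocarbenium ion pair; the terminal alkene carbon of 8 adds to the methide carbon (C3–C4) and the ring A oxygen then closes on the benzylic carbon stabilised by the para-hydroxyl (O1–C2). The closest known reactions are the achiral acid-promoted coupling of salicylaldehyde acetals with styrenes to 2-aryl-4-alkoxychromans and the chiral phosphoric acid (4+2) cycloadditions of ortho-quinone methides with hydroxystyrenes; new here is the asymmetric use of an alkoxy ortho-quinone methide made from an aldehyde. Ring C closes as an inverse-demand hetero-Diels–Alder (4+2), in its stepwise limit a 6-exo-trig capture of the para-quinone-methide-like cation by the phenol oxygen. C2 is set by the chiral phosphate, which binds the quinone methide and, through its P=O, the free hydroxyl of 8 and so exposes one face of the alkene; C4 follows from an endo approach (methoxy cis to aryl) and is erased in step 8, the C4 epimers being separated here so that the enantiopurity checked at C2 is the one carried forward. The step needs the styrene to react in preference to the two prenyl alkenes and only one quinone methide to form: the para-hydroxyl makes the vinyl group by far the better nucleophile, polarity fixes the regiochemistry, and the MOM ether on the C5 oxygen leaves a single phenol to build the heterodiene and stops the product from ionising at C4 into a second quinone methide.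

**Step 6**
Reactants: 12 (2S,4S)-2-(4-hydroxyphenyl)-4,7-dimethoxy-5-(methoxymethoxy)-6,8-bis(3-methylbut-2-en-1-yl)chromane
Product: 13 (2S,4S)-4,7-dimethoxy-5-(methoxymethoxy)-2-[4-(methoxymethoxy)phenyl]-6,8-bis(3-methylbut-2-en-1-yl)chromane
Conditions: MOMCl (1.5 equiv), i-Pr2NEt, CH2Cl2, 0 °C → rt
Reagents that add atoms: chloromethyl methyl ether, COCCl
Why: MOM ether formation on the only free hydroxyl under basic conditions that leave the acid-labile C4 methyl ether alone; it keeps the phenol out of the oxidation and lets both protecting groups leave together at the end.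

**Step 7**
Reactants: 13 (2S,4S)-4,7-dimethoxy-5-(methoxymethoxy)-2-[4-(methoxymethoxy)phenyl]-6,8-bis(3-methylbut-2-en-1-yl)chromane
Product: 14 (2S)-7-methoxy-5-(methoxymethoxy)-2-[4-(methoxymethoxy)phenyl]-6,8-bis(3-methylbut-2-en-1-yl)chroman-4-ol (mixture of C4 epimers)
Conditions: PPTS (0.3 equiv), THF/H2O (3:1), rt → 35 °C
Reagents that add atoms: water, O
Why: SN1 solvolysis of a benzylic ether, easy because the C4 cation is stabilised by three ring A oxygens (O1 and the C5 oxygen ortho, the C7 oxygen para), with the large excess of water trapping it as the alcohol while the aryl MOM ethers and C2 should not respond to so weak an acid; scrambling of C4 is of no consequence.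

**Step 8**
Reactants: 14 (2S)-7-methoxy-5-(methoxymethoxy)-2-[4-(methoxymethoxy)phenyl]-6,8-bis(3-methylbut-2-en-1-yl)chroman-4-ol
Product: 15 (2S)-7-methoxy-5-(methoxymethoxy)-2-[4-(methoxymethoxy)phenyl]-6,8-bis(3-methylbut-2-en-1-yl)chroman-4-one
Conditions: Dess–Martin periodinane (1.3 equiv), pyridine, CH2Cl2, 0 °C
Reagents that add atoms: none
Why: Dess–Martin oxidation of the secondary benzylic alcohol, buffered with pyridine so that the acid-sensitive alcohol does not ionise, removes the C4 stereocentre and should leave C2, the prenyl alkenes and the acetals untouched.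

**Step 9**
Reactants: 15 (2S)-7-methoxy-5-(methoxymethoxy)-2-[4-(methoxymethoxy)phenyl]-6,8-bis(3-methylbut-2-en-1-yl)chroman-4-one
Product: 17 (2S)-5-hydroxy-2-(4-hydroxyphenyl)-7-methoxy-6,8-bis(3-methylbut-2-en-1-yl)chroman-4-one, via C5-hydroxy mono-MOM flavanone 16 (not isolated)
Conditions: methanolic HCl (ca. 1 M), MeOH/THF, 40 °C, stopped as soon as 16 is consumed
Reagents that add atoms: none
Why: Acid-catalysed acetal methanolysis (MOM deprotection) removes the C5 ether first, helped by the peri carbonyl, then the aryl ether of ring B; acid, unlike base, does not open the flavanone to the chalcone, so C2 should keep its configuration, and such conditions are routinely tolerated by prenylated flavanones.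

**Compound list**
1 | 2,4,6-trihydroxybenzaldehyde | O=Cc1c(O)cc(O)cc1O | starting material
2 | 1-bromo-3-methylbut-2-ene (prenyl bromide) | CC(C)=CCBr | starting material
3 | 2,4,6-trihydroxy-3-(3-methylbut-2-en-1-yl)benzaldehyde | O=Cc1c(O)cc(O)c(CC=C(C)C)c1O | intermediate
4 | 2,4,6-trihydroxy-3,5-bis(3-methylbut-2-en-1-yl)benzaldehyde | O=Cc1c(O)c(CC=C(C)C)c(O)c(CC=C(C)C)c1O | intermediate
5 | 2,6-dihydroxy-4-methoxy-3,5-bis(3-methylbut-2-en-1-yl)benzaldehyde | COc1c(CC=C(C)C)c(O)c(C=O)c(O)c1CC=C(C)C | intermediate
6 | 2-hydroxy-4-methoxy-6-(methoxymethoxy)-3,5-bis(3-methylbut-2-en-1-yl)benzaldehyde | COCOc1c(CC=C(C)C)c(OC)c(CC=C(C)C)c(O)c1C=O | intermediate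
7 | 4-acetoxystyrene | CC(=O)Oc1ccc(C=C)cc1 | starting material
8 | 4-vinylphenol | C=Cc1ccc(O)cc1 | intermediate
9 | trimethyl orthoformate | COC(OC)OC | starting material
10 | 2-(dimethoxymethyl)-5-methoxy-3-(methoxymethoxy)-4,6-bis(3-methylbut-2-en-1-yl)phenol | COCOc1c(CC=C(C)C)c(OC)c(CC=C(C)C)c(O)c1C(OC)OC | intermediate
11 | 3-methoxy-6-(methoxymethylidene)-5-(methoxymethoxy)-2,4-bis(3-methylbut-2-en-1-yl)cyclohexa-2,4-dien-1-one | COC=C1C(=O)C(CC=C(C)C)=C(OC)C(CC=C(C)C)=C1OCOC | intermediate
12 | (2S,4S)-2-(4-hydroxyphenyl)-4,7-dimethoxy-5-(methoxymethoxy)-6,8-bis(3-methylbut-2-en-1-yl)chromane | COc1c(CC=C(C)C)c(OCOC)c2c(c1CC=C(C)C)O[C@H](c1ccc(O)cc1)C[C@@H]2OC | intermediate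
13 | (2S,4S)-4,7-dimethoxy-5-(methoxymethoxy)-2-[4-(methoxymethoxy)phenyl]-6,8-bis(3-methylbut-2-en-1-yl)chromane | COc1c(CC=C(C)C)c(OCOC)c2c(c1CC=C(C)C)O[C@H](c1ccc(OCOC)cc1)C[C@@H]2OC | intermediate
14 | (2S)-7-methoxy-5-(methoxymethoxy)-2-[4-(methoxymethoxy)phenyl]-6,8-bis(3-methylbut-2-en-1-yl)chroman-4-ol, C4 epimers | COc1c(CC=C(C)C)c(OCOC)c2c(c1CC=C(C)C)O[C@H](c1ccc(OCOC)cc1)CC2O | intermediate
15 | (2S)-7-methoxy-5-(methoxymethoxy)-2-[4-(methoxymethoxy)phenyl]-6,8-bis(3-methylbut-2-en-1-yl)chroman-4-one | COc1c(CC=C(C)C)c(OCOC)c2c(c1CC=C(C)C)O[C@H](c1ccc(OCOC)cc1)CC2=O | intermediate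
16 | (2S)-5-hydroxy-7-methoxy-2-[4-(methoxymethoxy)phenyl]-6,8-bis(3-methylbut-2-en-1-yl)chroman-4-one | COc1c(CC=C(C)C)c(O)c2c(c1CC=C(C)C)O[C@H](c1ccc(OCOC)cc1)CC2=O | intermediate
17 | (2S)-5-hydroxy-2-(4-hydroxyphenyl)-7-methoxy-6,8-bis(3-methylbut-2-en-1-yl)chroman-4-one | COc1c(CC=C(C)C)c(O)c2c(c1CC=C(C)C)O[C@H](c1ccc(O)cc1)CC2=O | target

**Step count**
Total: 9 steps. Longest linear sequence: 8 steps (1 → 4 → 5 → 6 → 12 → 13 → 14 → 15 → 17); step 4 is a one-step side branch.

**Steps most likely to fail**

Step 5. The chiral phosphate may discriminate poorly between the alkene faces, the acid may oligomerise the vinylphenol faster than the cycloaddition runs, or the acetal may ionise too slowly at low temperature. The fallback uses known chemistry, sets out from 6 and returns at 15. Excess MeMgBr in THF should add to the aldehyde to give 1-[2-hydroxy-4-methoxy-6-(methoxymethoxy)-3,5-bis(3-methylbut-2-en-1-yl)phenyl]ethanol F1, which is oxidised without purification (MnO2, CH2Cl2) to 1-[2-hydroxy-4-methoxy-6-(methoxymethoxy)-3,5-bis(3-methylbut-2-en-1-yl)phenyl]ethanone F2. Claisen–Schmidt condensation with purchased 4-(methoxymethoxy)benzaldehyde (KOH, EtOH) should give (E)-1-[2-hydroxy-4-methoxy-6-(methoxymethoxy)-3,5-bis(3-methylbut-2-en-1-yl)phenyl]-3-[4-(methoxymethoxy)phenyl]prop-2-en-1-one F3. Oxa-Michael closure (NaOAc, EtOH, reflux) gives racemic 7-methoxy-5-(methoxymethoxy)-2-[4-(methoxymethoxy)phenyl]-6,8-bis(3-methylbut-2-en-1-yl)chroman-4-one F4. Kinetic resolution by asymmetric transfer hydrogenation (RuCl(p-cymene)[(R,R)-TsDPEN] or its mirror image, whichever reduces the (2R) ketone faster, HCO2H/Et3N, to about half conversion) leaves the (2S) ketone 15 beside (2R,4R)-7-methoxy-5-(methoxymethoxy)-2-[4-(methoxymethoxy)phenyl]-6,8-bis(3-methylbut-2-en-1-yl)chroman-4-ol F5, which is removed by chromatography.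

Step 7. The C4 cation may lose the C3 proton (dehydration to the 2H-chromene) instead of taking up water, and prolonged acid may begin to ionise C2 or strip the MOM ethers. The fallback avoids the free alcohol and the solvolysis altogether; it sets out from 12 and returns at 17. Acetylation (Ac2O, pyridine) gives 4-[(2S,4S)-4,7-dimethoxy-5-(methoxymethoxy)-6,8-bis(3-methylbut-2-en-1-yl)chroman-2-yl]phenyl acetate F6. Its electron-poor ring B makes the C2 hydrogen a poor hydride donor, so DDQ in CH2Cl2/pH 7 buffer at 0 °C should abstract hydride only from C4, which is flanked by the methoxy group and the trioxygenated ring A. Water adds to the oxocarbenium ion and the hemiketal collapses to 4-[(2S)-7-methoxy-5-(methoxymethoxy)-6,8-bis(3-methylbut-2-en-1-yl)-4-oxochroman-2-yl]phenyl acetate F7. Methanolic HCl at 40 °C then removes the acetate and the MOM ether together to give 17.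

Step 1. Control over the number and site of alkylations may be poor (O- against C-prenylation, mono against geminal dialkylation), which would erode material throughput. The fallback installs the prenyl groups by sigmatropic rearrangement; it sets out from 1 and returns at 5. Selective methylation of the non-chelated hydroxyl (MeI, K2CO3, DMF) gives 2,6-dihydroxy-4-methoxybenzaldehyde F8. Twofold etherification with 3-chloro-3-methylbut-1-yne (DBU, cat. CuCl2, MeCN, 0 °C) gives 4-methoxy-2,6-bis[(2-methylbut-3-yn-2-yl)oxy]benzaldehyde F9. Semihydrogenation (H2, Pd/CaCO3 poisoned with Pb(OAc)2, quinoline, EtOAc) gives 4-methoxy-2,6-bis[(2-methylbut-3-en-2-yl)oxy]benzaldehyde F10. A double aromatic Claisen rearrangement (PhNEt2, 130 °C) can deliver the prenyl groups only to C3 and C5, the formyl carbon blocking the other ortho position, and gives 5.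

**Further compounds**
F1 | step 5 | 1-[2-hydroxy-4-methoxy-6-(methoxymethoxy)-3,5-bis(3-methylbut-2-en-1-yl)phenyl]ethanol | COCOc1c(CC=C(C)C)c(OC)c(CC=C(C)C)c(O)c1C(C)O
F2 | step 5 | 1-[2-hydroxy-4-methoxy-6-(methoxymethoxy)-3,5-bis(3-methylbut-2-en-1-yl)phenyl]ethanone | COCOc1c(CC=C(C)C)c(OC)c(CC=C(C)C)c(O)c1C(C)=O
F3 | step 5 | (E)-1-[2-hydroxy-4-methoxy-6-(methoxymethoxy)-3,5-bis(3-methylbut-2-en-1-yl)phenyl]-3-[4-(methoxymethoxy)phenyl]prop-2-en-1-one | COCOc1c(CC=C(C)C)c(OC)c(CC=C(C)C)c(O)c1C(=O)/C=C/c1ccc(OCOC)cc1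
F4 | step 5 | racemic 7-methoxy-5-(methoxymethoxy)-2-[4-(methoxymethoxy)phenyl]-6,8-bis(3-methylbut-2-en-1-yl)chroman-4-one | COc1c(CC=C(C)C)c(OCOC)c2c(c1CC=C(C)C)OC(c1ccc(OCOC)cc1)CC2=O
F5 | step 5 | (2R,4R)-7-methoxy-5-(methoxymethoxy)-2-[4-(methoxymethoxy)phenyl]-6,8-bis(3-methylbut-2-en-1-yl)chroman-4-ol | COc1c(CC=C(C)C)c(OCOC)c2c(c1CC=C(C)C)O[C@@H](c1ccc(OCOC)cc1)C[C@H]2O
F6 | step 7 | 4-[(2S,4S)-4,7-dimethoxy-5-(methoxymethoxy)-6,8-bis(3-methylbut-2-en-1-yl)chroman-2-yl]phenyl acetate | COc1c(CC=C(C)C)c(OCOC)c2c(c1CC=C(C)C)O[C@H](c1ccc(OC(C)=O)cc1)C[C@@H]2OC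
F7 | step 7 | 4-[(2S)-7-methoxy-5-(methoxymethoxy)-6,8-bis(3-methylbut-2-en-1-yl)-4-oxochroman-2-yl]phenyl acetate | COc1c(CC=C(C)C)c(OCOC)c2c(c1CC=C(C)C)O[C@H](c1ccc(OC(C)=O)cc1)CC2=O
F8 | step 1 | 2,6-dihydroxy-4-methoxybenzaldehyde | COc1cc(O)c(C=O)c(O)c1
F9 | step 1 | 4-methoxy-2,6-bis[(2-methylbut-3-yn-2-yl)oxy]benzaldehyde | COc1cc(OC(C)(C)C#C)c(C=O)c(OC(C)(C)C#C)c1
F10 | step 1 | 4-methoxy-2,6-bis[(2-methylbut-3-en-2-yl)oxy]benzaldehyde | COc1cc(OC(C)(C)C=C)c(C=O)c(OC(C)(C)C=C)c1
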